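Which flask closes more of its substrate to ring, hot zeta or cold theta?

| flask | substrate | activator | temperature | time |
|---|---|---|---|---|
| zeta | 0.020 M | 1.05 equiv | 55 °C | 6.0 d |
| theta | 0.020 M | 1.05 equiv | 35 °C | 6.0 d |

    activated form → ring (k1 = 6.9 × 10⁻⁶ s⁻¹, Ea1 = 103 kJ mol⁻¹)
    crystals ⇌ ring, rate k2*(cs2 - [ring]) while solid is left; crystals form when [ring] > cs2 (cs2 = 4.8 mM, k2 = 1.0 × 10⁻⁴ s⁻¹)
    substrate + activator → activated form (k3 = 0.0011 L mol⁻¹ s⁻¹, Ea3 = 77.0 kJ mol⁻¹)
    substrate + activated form → open dimer (k4 = 0.0029 L mol⁻¹ s⁻¹, Ea4 = 50.0 kJ mol⁻¹)
    (constants at 35 °C)

- a species is counted by the substrate in it: one open dimer counts as two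
- amounts and yields of ring count crystals too
- given per volume of solution although it is solid: crystals
- the list of constants is for 35 °C, to be carried to other temperatures by the activation energies

1. the flask that comes out highest in amount of ring, in percent of the substrate charged, or "all alike" when all lie within 1.5 percentage points (zeta / theta / all alike)
2. ring at the end, in percent of the substrate charged, zeta
3. ring at the end, in percent of the substrate charged, theta

Substrate meets activator and becomes activated form. Activated form then either closes to ring or captures a second substrate as open dimer. Count turnovers for one activated form. In theta it closes at 6.9 × 10⁻⁶ s⁻¹, and at the charged substrate it captures at 5.80 × 10⁻⁵ s⁻¹. Their ratio is 8.41. Call it the dimer number D, the capture turnovers per closing turnover at the charged substrate; it is a selectivity factor turned upside down. Heating to 55 °C speeds closure by a factor 12, more than capture at 3.3, so zeta has D = 2.38.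

Now take two extreme versions. Suppose activation were instant. Substrate is then gone before any capture, and ring is 100%. Suppose instead activation were far slower than closure. Activated form then stays low, and each one chooses on arrival. With substrate at a fraction s of its charge, it closes with share 1/(1+Ds). Closing uses one substrate and capture uses two, so each substrate consumed gives 1/(1+2Ds) of ring. Adding this up from full to empty gives ring = ln(1+2D)/(2D). I call this reckoned value the floor: 36.8% for zeta and 17.1% for theta.

I expect the real flasks to lie between. In zeta, activation of a substrate with about 0.020 M of activator runs at 1.37 × 10⁻⁴ s⁻¹, faster than closure at 8.00 × 10⁻⁵ s⁻¹, so I expect activated form to pile up early and zeta to land above its floor. But capture has a larger constant than activation, in zeta and in theta, so I expect each flask a little above its floor, with zeta ahead by about 20 percentage points. In theta, 6.0 d is 3.58 closing lifetimes, so little activated form should remain.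

The forecast says zeta, with 44% for zeta and 26% for theta, holding that “Ring closure has the highest activation energy”.

The simulation gives zeta, with 47.8% in zeta and 26.8% in theta, which is 21 points apart. Zeta stands 11 points above its floor. Capture is the main reason for zeta's shortfall: with that step struck out, ring in zeta climbs from 47.8% to 99.8%. A neighbour of zeta with 0.0080 M of substrate has D = 0.953, so its floor is 56.0%, and that neighbour gives 61.9% of ring.

The constants were chosen freely; the result is computed.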